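**Retrosynthetic overview**
1. Neocryptomerin ⇒ (hydrogenolysis of four benzyl ethers) protected biflavone ⇒ (I2/DMSO oxidative closure) 2'-hydroxychalcone. This closure forms the pyranone of the 7-methoxy unit, the second and last ring built.
2. Key C–C disconnection at the chalcone Cα=Cβ bond ⇒ intermolecular Claisen–Schmidt aldol condensation. The partners are a flavone-bearing 4-aryloxybenzaldehyde and 2-benzyloxy-6-hydroxy-4-methoxyacetophenone (from phloracetophenone).
3. Diaryl ether C–O ⇒ SNAr of 6-hydroxy-5,7,4'-trimethoxyflavone on 4-fluorobenzaldehyde. A Me→Bn exchange follows, so the only OMe in the target comes from the other half.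
4. 6-Hydroxyflavone ⇒ chalcone ⇒ a first Claisen–Schmidt aldol of 3-benzyloxy-6-hydroxy-2,4-dimethoxyacetophenone with anisaldehyde. The pyranone of the 6-aryloxy unit is the first ring built.
5. That acetophenone ⇒ syringaldehyde by Dakin oxidation, diacetylation and Fries rearrangement. All four benzene rings are bought and only the two pyranones are constructed.

Assumption: the target SMILES has no stereocentre or stable stereoaxis, so neocryptomerin is one achiral compound and needs no enantiocontrol. The only stereo-elements en route are E-chalcone alkenes and transient racemic centres, all erased on aromatisation.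

**Step 1**
Reactants: 1 syringaldehyde (4-hydroxy-3,5-dimethoxybenzaldehyde)
Product: 3 2,6-dimethoxybenzene-1,4-diol, via aryl formate 2 (not isolated)
Conditions: 30% aq H2O2 (1.2 equiv), NaOH (2.1 equiv), H2O–THF, 0 °C → rt, N2; then 2 M HCl
Reagents that add atoms: hydrogen peroxide (OO)
Why: Dakin oxidation, in which hydroperoxide adds to the aldehyde of the electron-rich p-hydroxyaryl ring, the aryl group migrates to oxygen and formate 2 is saponified in the same pot, with no stereocentre formed.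

**Step 2**
Reactants: 3 2,6-dimethoxybenzene-1,4-diol
Product: 4 2,6-dimethoxybenzene-1,4-diyl diacetate
Conditions: Ac2O (3 equiv), pyridine, DMAP (cat.), 0 °C → rt
Reagents that add atoms: acetic anhydride (CC(=O)OC(C)=O)
Why: DMAP-catalysed exhaustive O-acetylation converts the air-sensitive hydroquinone into a stable, symmetric Fries substrate.

**Step 3**
Reactants: 4 2,6-dimethoxybenzene-1,4-diyl diacetate
Product: 6 1-(3,6-dihydroxy-2,4-dimethoxyphenyl)ethanone, via Fries acetate 5 (not isolated)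
Conditions: BF3·OEt2 (3 equiv), AcOH, 90 °C, 3 h; H2O quench; crude in MeOH, HCl (cat.), reflux
Reagents that add atoms: none
Why: Fries rearrangement, in which the only two free ring positions are equivalent and lie ortho to the unhindered acetate, so a single acetophenone forms with its chelated OH next to C–H, and acid transesterification then frees the hindered acetate.

**Step 4**
Reactants: 6 1-(3,6-dihydroxy-2,4-dimethoxyphenyl)ethanone
Product: 7 1-[3-(benzyloxy)-6-hydroxy-2,4-dimethoxyphenyl]ethanone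
Conditions: BnBr (1.05 equiv), K2CO3 (1.2 equiv), acetone, reflux, N2
Reagents that add atoms: benzyl bromide (BrCc1ccccc1)
Why: Williamson etherification, in which the OH ortho to the acetyl group is tied up in a strong hydrogen bond to C=O, so one equivalent of BnBr alkylates only the non-chelated 3-OH.

**Step 5**
Reactants: 7 1-[3-(benzyloxy)-6-hydroxy-2,4-dimethoxyphenyl]ethanone; 8 4-methoxybenzaldehyde
Product: 10 (E)-1-[3-(benzyloxy)-6-hydroxy-2,4-dimethoxyphenyl]-3-(4-methoxyphenyl)prop-2-en-1-one, via aldol adduct 9 (not isolated)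
Conditions: KOH (50% aq, 10 equiv), EtOH, rt, 48 h; then 1 M HCl, 0 °C
Reagents that add atoms: none
Why: Claisen–Schmidt crossed aldol condensation, in which only 7 is enolisable and only 8 is an aldehyde, and E1cB dehydration of racemic 9 gives the conjugated E-enone under thermodynamic control.

**Step 6**
Reactants: 10 (E)-1-[3-(benzyloxy)-6-hydroxy-2,4-dimethoxyphenyl]-3-(4-methoxyphenyl)prop-2-en-1-one
Product: 12 6-(benzyloxy)-5,7-dimethoxy-2-(4-methoxyphenyl)-4H-chromen-4-one, via flavanone 11 (not isolated)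
Conditions: I2 (10 mol%), DMSO, 120 °C, 3 h
Reagents that add atoms: none
Why: I2/DMSO oxidative cyclisation of a 2'-hydroxychalcone, in which oxa-Michael closure through the only free phenol places OBn at C6, and iodination/HI elimination (HI re-oxidised by DMSO) aromatises racemic 11 and erases its C2 centre.

**Step 7**
Reactants: 12 6-(benzyloxy)-5,7-dimethoxy-2-(4-methoxyphenyl)-4H-chromen-4-one
Product: 13 6-hydroxy-5,7-dimethoxy-2-(4-methoxyphenyl)-4H-chromen-4-one
Conditions: H2 (1 atm), 10% Pd/C, EtOAc–MeOH, rt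
Reagents that add atoms: none
Why: Catalytic hydrogenolysis cleaves only the benzylic C–O bond, while aryl methyl ethers and the γ-pyrone C2=C3 bond are inert at 1 atm and rt.

**Step 8**
Reactants: 13 6-hydroxy-5,7-dimethoxy-2-(4-methoxyphenyl)-4H-chromen-4-one; 14 4-fluorobenzaldehyde
Product: 15 4-{[5,7-dimethoxy-2-(4-methoxyphenyl)-4-oxo-4H-chromen-6-yl]oxy}benzaldehyde
Conditions: 14 (1.5 equiv), Cs2CO3 (1.5 equiv), dry DMSO, 100 °C, N2, 12 h
Reagents that add atoms: none
Why: SNAr (addition–elimination), in which the electron-rich caesium phenoxide attacks the C–F carbon para to the formyl group through a Meisenheimer complex, and no aldol side reaction is possible because neither partner carries an enolisable ketone at this stage.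

**Step 9**
Reactants: 15 4-{[5,7-dimethoxy-2-(4-methoxyphenyl)-4-oxo-4H-chromen-6-yl]oxy}benzaldehyde
Product: 16 4-{[5,7-dihydroxy-2-(4-hydroxyphenyl)-4-oxo-4H-chromen-6-yl]oxy}benzaldehyde
Conditions: BBr3 (8 equiv), CH2Cl2, −78 °C → rt, 16 h; then ice, 1 M HCl–THF, rt
Reagents that add atoms: none
Why: Lewis-acid aryl methyl ether cleavage, in which bromide attacks each boron-activated O–CH3 in an SN2 step, the diaryl ether has no sp3 C–O bond and survives, and the closed pyranone fixes the 6-aryloxy regiochemistry.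

**Step 10**
Reactants: 16 4-{[5,7-dihydroxy-2-(4-hydroxyphenyl)-4-oxo-4H-chromen-6-yl]oxy}benzaldehyde
Product: 17 4-({5,7-bis(benzyloxy)-2-[4-(benzyloxy)phenyl]-4-oxo-4H-chromen-6-yl}oxy)benzaldehyde
Conditions: BnBr (4.5 equiv), K2CO3 (6 equiv), DMF, 70 °C, 12 h
Reagents that add atoms: benzyl bromide (BrCc1ccccc1)
Why: Exhaustive Williamson etherification, in which excess reagent and heat also alkylate the chelated 5-OH, giving hydrogenolysable groups orthogonal to the future 7-OMe and leaving the non-enolisable aldehyde untouched.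

**Step 11**
Reactants: 18 2',4',6'-trihydroxyacetophenone
Product: 19 1-(2,6-dihydroxy-4-methoxyphenyl)ethanone
Conditions: Me2SO4 (1.0 equiv), K2CO3 (1.0 equiv), acetone, reflux, 6 h
Reagents that add atoms: dimethyl sulfate (COS(=O)(=O)OC)
Why: Selective Williamson methylation, in which the 4-OH is the most acidic hydroxyl and the only one not hydrogen-bonded to the acetyl group, so one equivalent of reagent reacts there first and over-methylated material is removed by chromatography.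

**Step 12**
Reactants: 19 1-(2,6-dihydroxy-4-methoxyphenyl)ethanone
Product: 20 1-[2-(benzyloxy)-6-hydroxy-4-methoxyphenyl]ethanone
Conditions: BnBr (1.05 equiv), K2CO3 (1.2 equiv), acetone, reflux
Reagents that add atoms: benzyl bromide (BrCc1ccccc1)
Why: Williamson mono-benzylation of two equivalent ortho-hydroxyls, which stops after one alkylation because the remaining OH is firmly chelated to the carbonyl.

**Step 13**
Reactants: 17 4-({5,7-bis(benzyloxy)-2-[4-(benzyloxy)phenyl]-4-oxo-4H-chromen-6-yl}oxy)benzaldehyde; 20 1-[2-(benzyloxy)-6-hydroxy-4-methoxyphenyl]ethanone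
Product: 22 (E)-1-[2-(benzyloxy)-6-hydroxy-4-methoxyphenyl]-3-[4-({5,7-bis(benzyloxy)-2-[4-(benzyloxy)phenyl]-4-oxo-4H-chromen-6-yl}oxy)phenyl]prop-2-en-1-one, via aldol adduct 21 (not isolated)
Conditions: KOH (50% aq, 12 equiv), EtOH–THF 1:1, rt, 48 h, N2; then 1 M HCl, 0 °C
Reagents that add atoms: none
Why: Intermolecular Claisen–Schmidt aldol condensation, in which 20 is the only enolisable partner and 17 the only aldehyde, E1cB dehydration of racemic 21 gives the E-enone, and the fully O-alkylated flavone tolerates KOH at rt (if opened, its single free phenol can only reclose to the same ring in step 14).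

**Step 14**
Reactants: 22 (E)-1-[2-(benzyloxy)-6-hydroxy-4-methoxyphenyl]-3-[4-({5,7-bis(benzyloxy)-2-[4-(benzyloxy)phenyl]-4-oxo-4H-chromen-6-yl}oxy)phenyl]prop-2-en-1-one
Product: 24 5,7-bis(benzyloxy)-6-{4-[5-(benzyloxy)-7-methoxy-4-oxo-4H-chromen-2-yl]phenoxy}-2-[4-(benzyloxy)phenyl]-4H-chromen-4-one, via flavanone 23 (not isolated)
Conditions: I2 (15 mol%), DMSO, 120 °C, 3 h
Reagents that add atoms: none
Why: I2/DMSO oxidative cyclisation, in which oxa-Michael closure by the one free phenol gives racemic 23, dehydrogenation places OBn at C5 and OMe at C7, and any 5-O-debenzylated by-product converges on the target in step 15.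

**Step 15**
Reactants: 24 5,7-bis(benzyloxy)-6-{4-[5-(benzyloxy)-7-methoxy-4-oxo-4H-chromen-2-yl]phenoxy}-2-[4-(benzyloxy)phenyl]-4H-chromen-4-one
Product: 25 neocryptomerin
Conditions: H2 (1 atm), 10% Pd/C, THF–MeOH 1:1, rt
Reagents that add atoms: none
Why: Global catalytic hydrogenolysis removes all four benzyl ethers under neutral conditions that leave the aryl methyl ether, the diaryl ether and both γ-pyrone rings intact, and the product is achiral.

**Compound list**
1 | syringaldehyde (4-hydroxy-3,5-dimethoxybenzaldehyde) | COc1cc(C=O)cc(OC)c1O | starting material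
2 | 4-hydroxy-3,5-dimethoxyphenyl formate | COc1cc(OC=O)cc(OC)c1O | intermediate
3 | 2,6-dimethoxybenzene-1,4-diol | COc1cc(O)cc(OC)c1O | intermediate
4 | 2,6-dimethoxybenzene-1,4-diyl diacetate | COc1cc(OC(C)=O)cc(OC)c1OC(C)=O | intermediate
5 | 3-acetyl-4-hydroxy-2,6-dimethoxyphenyl acetate | CC(=O)Oc1c(OC)cc(O)c(C(C)=O)c1OC | intermediate
6 | 1-(3,6-dihydroxy-2,4-dimethoxyphenyl)ethanone | CC(=O)c1c(O)cc(OC)c(O)c1OC | intermediate
7 | 1-[3-(benzyloxy)-6-hydroxy-2,4-dimethoxyphenyl]ethanone | CC(=O)c1c(O)cc(OC)c(OCc2ccccc2)c1OC | intermediate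
8 | 4-methoxybenzaldehyde | COc1ccc(C=O)cc1 | starting material
9 | rac-1-[3-(benzyloxy)-6-hydroxy-2,4-dimethoxyphenyl]-3-hydroxy-3-(4-methoxyphenyl)propan-1-one | COc1ccc(C(O)CC(=O)c2c(O)cc(OC)c(OCc3ccccc3)c2OC)cc1 | intermediate
10 | (E)-1-[3-(benzyloxy)-6-hydroxy-2,4-dimethoxyphenyl]-3-(4-methoxyphenyl)prop-2-en-1-one | COc1ccc(/C=C/C(=O)c2c(O)cc(OC)c(OCc3ccccc3)c2OC)cc1 | intermediate
11 | rac-6-(benzyloxy)-5,7-dimethoxy-2-(4-methoxyphenyl)chroman-4-one | COc1ccc(C2CC(=O)c3c(OC)c(OCc4ccccc4)c(OC)cc3O2)cc1 | intermediate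
12 | 6-(benzyloxy)-5,7-dimethoxy-2-(4-methoxyphenyl)-4H-chromen-4-one | COc1ccc(-c2cc(=O)c3c(OC)c(OCc4ccccc4)c(OC)cc3o2)cc1 | intermediate
13 | 6-hydroxy-5,7-dimethoxy-2-(4-methoxyphenyl)-4H-chromen-4-one | COc1ccc(-c2cc(=O)c3c(OC)c(O)c(OC)cc3o2)cc1 | intermediate
14 | 4-fluorobenzaldehyde | O=Cc1ccc(F)cc1 | starting material
15 | 4-{[5,7-dimethoxy-2-(4-methoxyphenyl)-4-oxo-4H-chromen-6-yl]oxy}benzaldehyde | COc1ccc(-c2cc(=O)c3c(OC)c(Oc4ccc(C=O)cc4)c(OC)cc3o2)cc1 | intermediate
16 | 4-{[5,7-dihydroxy-2-(4-hydroxyphenyl)-4-oxo-4H-chromen-6-yl]oxy}benzaldehyde | O=Cc1ccc(Oc2c(O)cc3oc(-c4ccc(O)cc4)cc(=O)c3c2O)cc1 | intermediate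
17 | 4-({5,7-bis(benzyloxy)-2-[4-(benzyloxy)phenyl]-4-oxo-4H-chromen-6-yl}oxy)benzaldehyde | O=Cc1ccc(Oc2c(OCc3ccccc3)cc3oc(-c4ccc(OCc5ccccc5)cc4)cc(=O)c3c2OCc2ccccc2)cc1 | intermediate
18 | 2',4',6'-trihydroxyacetophenone | CC(=O)c1c(O)cc(O)cc1O | starting material
19 | 1-(2,6-dihydroxy-4-methoxyphenyl)ethanone | CC(=O)c1c(O)cc(OC)cc1O | intermediate
20 | 1-[2-(benzyloxy)-6-hydroxy-4-methoxyphenyl]ethanone | CC(=O)c1c(O)cc(OC)cc1OCc1ccccc1 | intermediate
21 | rac-1-[2-(benzyloxy)-6-hydroxy-4-methoxyphenyl]-3-hydroxy-3-[4-({5,7-bis(benzyloxy)-2-[4-(benzyloxy)phenyl]-4-oxo-4H-chromen-6-yl}oxy)phenyl]propan-1-one | COc1cc(O)c(C(=O)CC(O)c2ccc(Oc3c(OCc4ccccc4)cc4oc(-c5ccc(OCc6ccccc6)cc5)cc(=O)c4c3OCc3ccccc3)cc2)c(OCc2ccccc2)c1 | intermediate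
22 | (E)-1-[2-(benzyloxy)-6-hydroxy-4-methoxyphenyl]-3-[4-({5,7-bis(benzyloxy)-2-[4-(benzyloxy)phenyl]-4-oxo-4H-chromen-6-yl}oxy)phenyl]prop-2-en-1-one | COc1cc(O)c(C(=O)/C=C/c2ccc(Oc3c(OCc4ccccc4)cc4oc(-c5ccc(OCc6ccccc6)cc5)cc(=O)c4c3OCc3ccccc3)cc2)c(OCc2ccccc2)c1 | intermediate
23 | rac-5,7-bis(benzyloxy)-6-{4-[5-(benzyloxy)-7-methoxy-4-oxochroman-2-yl]phenoxy}-2-[4-(benzyloxy)phenyl]-4H-chromen-4-one | COc1cc2OC(CC(=O)c2c(OCc2ccccc2)c1)c1ccc(Oc2c(OCc3ccccc3)cc3oc(-c4ccc(OCc5ccccc5)cc4)cc(=O)c3c2OCc2ccccc2)cc1 | intermediate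
24 | 5,7-bis(benzyloxy)-6-{4-[5-(benzyloxy)-7-methoxy-4-oxo-4H-chromen-2-yl]phenoxy}-2-[4-(benzyloxy)phenyl]-4H-chromen-4-one | COc1cc(OCc2ccccc2)c2c(=O)cc(-c3ccc(Oc4c(OCc5ccccc5)cc5oc(-c6ccc(OCc7ccccc7)cc6)cc(=O)c5c4OCc4ccccc4)cc3)oc2c1 | intermediate
25 | neocryptomerin, 5,7-dihydroxy-6-[4-(5-hydroxy-7-methoxy-4-oxo-4H-chromen-2-yl)phenoxy]-2-(4-hydroxyphenyl)-4H-chromen-4-one | COc1cc(O)c2c(=O)cc(-c3ccc(Oc4c(O)cc5oc(-c6ccc(O)cc6)cc(=O)c5c4O)cc3)oc2c1 | target

**Total step count:** 15. **Longest linear sequence:** 13 (steps 1–10, then 13–15). Steps 11–12 form the convergent branch.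

**Three steps most likely to fail**

Step 8 (SNAr by a phenoxide flanked by two methoxy groups). The fallback sets out from 13 and comes back at 15. It replaces addition–elimination by metal-free ligand coupling on iodine(III), which tolerates di-ortho-substituted phenols. 4-Formylphenylboronic acid and 4-(diacetoxyiodo)anisole are combined with BF3·OEt2 in CH2Cl2 at 0 °C. Washing with aq NaBF4 then gives (4-formylphenyl)(4-methoxyphenyl)iodonium tetrafluoroborate F1. The potassium phenoxide of 13 (t-BuOK, THF, 0 → 40 °C) attacks the iodine centre. The electron-poorer formylphenyl group is transferred to oxygen, which gives 15 directly.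

Step 9 (BBr3 in the presence of a free aryl aldehyde, which risks benzal bromide formation or Friedel–Crafts condensation). The fallback sets out from 15 and comes back at 17, bypassing 16. The aldehyde is masked before the Lewis acid is used.
- Propane-1,3-dithiol and BF3·OEt2 (CH2Cl2, 0 °C) react only at the aldehyde, because the pyrone carbonyl is inert. This gives 6-[4-(1,3-dithian-2-yl)phenoxy]-5,7-dimethoxy-2-(4-methoxyphenyl)-4H-chromen-4-one F2.
- BBr3 (CH2Cl2, −78 °C → rt) then gives 6-[4-(1,3-dithian-2-yl)phenoxy]-5,7-dihydroxy-2-(4-hydroxyphenyl)-4H-chromen-4-one F3.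
- BnBr/K2CO3/DMF gives 5,7-bis(benzyloxy)-2-[4-(benzyloxy)phenyl]-6-[4-(1,3-dithian-2-yl)phenoxy]-4H-chromen-4-one F4.
- Alkylative hydrolysis (MeI, CaCO3, MeCN–H2O, 50 °C) releases aldehyde 17.

Step 13 (aldol condensation of a large, poorly soluble aldehyde while a flavone is exposed to KOH). The fallback sets out from 17, with 20 as partner, and comes back at 24, bypassing 22. The same two fragments are joined at the higher oxidation level by C-acylation of a preformed enolate, so no aqueous base or oxidative cyclisation is needed.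
- Pinnick oxidation (NaClO2, NaH2PO4, 2-methyl-2-butene, t-BuOH–THF–H2O) gives 4-({5,7-bis(benzyloxy)-2-[4-(benzyloxy)phenyl]-4-oxo-4H-chromen-6-yl}oxy)benzoic acid F5.
- Oxalyl chloride with cat. DMF (CH2Cl2) gives 4-({5,7-bis(benzyloxy)-2-[4-(benzyloxy)phenyl]-4-oxo-4H-chromen-6-yl}oxy)benzoyl chloride F6.
- The dilithio dianion of 20 (LiHMDS, 3.2 equiv, THF, −78 °C) is acylated on carbon by F6. This gives 1-[2-(benzyloxy)-6-hydroxy-4-methoxyphenyl]-3-[4-({5,7-bis(benzyloxy)-2-[4-(benzyloxy)phenyl]-4-oxo-4H-chromen-6-yl}oxy)phenyl]propane-1,3-dione F7.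
- Cyclodehydration (p-TsOH cat., toluene, 90 °C) gives 24.

**Further compounds**
F1 | step 8 | (4-formylphenyl)(4-methoxyphenyl)iodonium tetrafluoroborate | O=Cc1ccc([I+]c2ccc(OC)cc2)cc1.F[B-](F)(F)F
F2 | step 9 | 6-[4-(1,3-dithian-2-yl)phenoxy]-5,7-dimethoxy-2-(4-methoxyphenyl)-4H-chromen-4-one | COc1ccc(-c2cc(=O)c3c(OC)c(Oc4ccc(C5SCCCS5)cc4)c(OC)cc3o2)cc1
F3 | step 9 | 6-[4-(1,3-dithian-2-yl)phenoxy]-5,7-dihydroxy-2-(4-hydroxyphenyl)-4H-chromen-4-one | Oc1ccc(-c2cc(=O)c3c(O)c(Oc4ccc(C5SCCCS5)cc4)c(O)cc3o2)cc1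
F4 | step 9 | 5,7-bis(benzyloxy)-2-[4-(benzyloxy)phenyl]-6-[4-(1,3-dithian-2-yl)phenoxy]-4H-chromen-4-one | C1(SCCCS1)c1ccc(Oc2c(OCc3ccccc3)cc3oc(-c4ccc(OCc5ccccc5)cc4)cc(=O)c3c2OCc2ccccc2)cc1
F5 | step 13 | 4-({5,7-bis(benzyloxy)-2-[4-(benzyloxy)phenyl]-4-oxo-4H-chromen-6-yl}oxy)benzoic acid | OC(=O)c1ccc(Oc2c(OCc3ccccc3)cc3oc(-c4ccc(OCc5ccccc5)cc4)cc(=O)c3c2OCc2ccccc2)cc1
F6 | step 13 | 4-({5,7-bis(benzyloxy)-2-[4-(benzyloxy)phenyl]-4-oxo-4H-chromen-6-yl}oxy)benzoyl chloride | ClC(=O)c1ccc(Oc2c(OCc3ccccc3)cc3oc(-c4ccc(OCc5ccccc5)cc4)cc(=O)c3c2OCc2ccccc2)cc1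
F7 | step 13 | 1-[2-(benzyloxy)-6-hydroxy-4-methoxyphenyl]-3-[4-({5,7-bis(benzyloxy)-2-[4-(benzyloxy)phenyl]-4-oxo-4H-chromen-6-yl}oxy)phenyl]propane-1,3-dione | COc1cc(O)c(C(=O)CC(=O)c2ccc(Oc3c(OCc4ccccc4)cc4oc(-c5ccc(OCc6ccccc6)cc5)cc(=O)c4c3OCc3ccccc3)cc2)c(OCc2ccccc2)c1
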